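**Plan**
- **Numbering and enabling feature:** the arene is C1(OH), C2 and C3 (OMe), C4(OH), C5(CH3), C6 (side chain C1' to C24'). The C1 phenol oxygen and C3' are the ends of the path O–C1–C6–C1'–C2'=C3'. They can be tied into the pyran ring of a 4H-chromene, where C3' becomes the enol-ether carbon C2 and can carry a metal and an aryloxy leaving group at once.
- **Cuts:** first C3'–C4' together with C3'–CH3 (chromen-2-yl metal + C26 alkyl metal + MeI in one flask). In the chain, C7'–C8' with C7'–CH3 (same reaction type on 2,3-dihydrofuran) and C8'–C9' (one-carbon homologation of geranylgeranyl bromide). In the arene part, C6–C1' and O–C3' (acrylic acid on the hydroquinone).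
- **Forward order:** C20 alcohol → C21 iodide → C26 iodide. In parallel, quinone → hydroquinone → dihydrocoumarin (pyranone ring closed on the only free arene C–H and the neighbouring OH) → ketene acetal phosphate → 2-stannyl-4H-chromene. The union opens the pyran ring again and frees the C1 OH, and desilylation of O4 ends the route.
- **Stereochemistry:** 10'E, 14'E and 18'E come with geranylgeraniol. 6'E and 2'E each come from a cyclic enol ether (ring O cis to ring CH2), inversion at the migration terminus and retention in the methylation.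

Key step: step 11

Assumption: (2E,6E,10E)-geranylgeraniol of high isomeric purity, 2,3-dimethoxy-5-methyl-1,4-benzoquinone, 2,3-dihydrofuran and acrylic acid are taken as commercial.

Step 1
Reactants: 1 (2E,6E,10E)-geranylgeraniol
Product: 2 (2E,6E,10E)-geranylgeranyl bromide
Conditions: PBr3, Et2O, 0 °C
Reagents that add atoms: phosphorus tribromide BrP(Br)Br
Why: Bromination of a primary allylic alcohol through its phosphite ester (SN2 displacement by bromide) at 0 °C leaves the 2E olefin in place and creates no stereocentre.

Step 2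
Reactants: 2 geranylgeranyl bromide
Product: 3 phenyl (3E,7E,11E)-4,8,12,16-tetramethylheptadeca-3,7,11,15-tetraen-1-yl sulfide (homogeranylgeranyl phenyl sulfide)
Conditions: PhSCH3, n-BuLi, DABCO, THF, 0 °C; CuI, −78 °C; then 2, −78 °C → rt
Reagents that add atoms: thioanisole CSc1ccccc1, delivered as (phenylthio)methylcopper [Cu]CSc1ccccc1
Why: Alkylation of a sulfur-stabilised carbanion, delivered as its copper derivative, takes place at the unhindered primary allylic carbon (SN2) and adds the one carbon that becomes C8'.

Step 3
Reactants: 3 homogeranylgeranyl phenyl sulfide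
Product: 5 (3E,7E,11E)-1-iodo-4,8,12,16-tetramethylheptadeca-3,7,11,15-tetraene (homogeranylgeranyl iodide), via methylphenylsulfonium iodide 4 (not isolated)
Conditions: MeI (excess), NaI, DMF, 70 °C
Reagents that add atoms: methyl iodide CI; sodium iodide [Na+].[I-] (iodide pool)
Why: S-Methylation to sulfonium salt 4 turns the sulfur into a leaving group and iodide then attacks the primary homoallylic carbon (SN2 dealkylation of a sulfonium salt, the known one-carbon chain extension of halides to iodides), while attack at the S-methyl group is merely the reverse reaction.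

Step 4
Reactants: 5 homogeranylgeranyl iodide; 6 2,3-dihydrofuran
Product: 11 (3E,7E,11E,15E)-4,8,12,16,20-pentamethylhenicosa-3,7,11,15,19-pentaen-1-ol (homogeranylfarnesol), via homogeranylgeranyllithium 7 (not isolated), via 5-lithio-2,3-dihydrofuran 8 (not isolated), via mixed lithium cuprate 9 (not isolated), via alkenylcopper lithium alkoxide 10 (not isolated)
Conditions: 5, t-BuLi (2 equiv), Et2O/pentane, −78 °C; 6, t-BuLi, THF, −78 → 0 °C; CuBr·SMe2, Et2O/Me2S, −78 °C, 7 then 8; → rt; MeI, 0 °C → rt; aq. NH4Cl
Reagents that add atoms: methyl iodide CI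
Why: 1,2-Metallate rearrangement of an α-alkoxyalkenyl cuprate, a known route to isoprenoid homoallylic alcohols, in which the alkyl ligand of 9 migrates from copper to C5 of the dihydrofuran with inversion and ring opening, so that the copper of 10 ends cis to the CH2CH2O arm (ring O and C3 were cis) and methylation with retention sets the new 3E olefin.

Step 5
Reactants: 11 homogeranylfarnesol
Product: 12 (3E,7E,11E,15E)-1-iodo-4,8,12,16,20-pentamethylhenicosa-3,7,11,15,19-pentaene (homogeranylfarnesyl iodide)
Conditions: I2, PPh3, imidazole, CH2Cl2, 0 °C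
Reagents that add atoms: iodine II
Why: Appel-type iodination converts the primary alcohol through its alkoxyphosphonium salt by SN2 attack of iodide under neutral conditions that do not touch the five olefins.

Step 6
Reactants: 13 2,3-dimethoxy-5-methyl-1,4-benzoquinone
Product: 14 2,3-dimethoxy-5-methylbenzene-1,4-diol
Conditions: Na2S2O4, Et2O/H2O, rt, N2
Reagents that add atoms: none
Why: Dithionite reduction of a benzoquinone to its hydroquinone is fast in a two-phase system and adds only two hydrogens.

Step 7
Reactants: 14 2,3-dimethoxy-5-methylbenzene-1,4-diol; 15 acrylic acid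
Product: 16 6-hydroxy-7,8-dimethoxy-5-methylchroman-2-one
Conditions: CH3SO3H, 70 °C, N2
Reagents that add atoms: none
Why: Acid-mediated Friedel–Crafts conjugate hydroarylation of acrylic acid followed by lactonisation, as in the known dihydrocoumarin syntheses from alkylated hydroquinones, can occur only at C6, the single free arene position, and only the neighbouring C1 hydroxyl can close the six-membered lactone.

Step 8
Reactants: 16 6-hydroxy-7,8-dimethoxy-5-methylchroman-2-one
Product: 17 6-(tert-butyldimethylsilyloxy)-7,8-dimethoxy-5-methylchroman-2-one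
Conditions: TBSOTf, 2,6-lutidine, CH2Cl2, 0 °C
Reagents that add atoms: tert-butyldimethylsilyl triflate CC(C)(C)[Si](C)(C)OS(=O)(=O)C(F)(F)F
Why: Silylation of the one remaining phenol with a silyl triflate and a non-nucleophilic base avoids acyl transfer from the aryl lactone and masks O4 against the bases to come.

Step 9
Reactants: 17 silylated chroman-2-one
Product: 19 6-(tert-butyldimethylsilyloxy)-7,8-dimethoxy-5-methyl-4H-chromen-2-yl diphenyl phosphate, via potassium lactone enolate 18 (not isolated)
Conditions: (PhO)2P(O)Cl, KN(SiMe3)2, THF/DMPU, −78 °C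
Reagents that add atoms: diphenyl chlorophosphate O=P(Cl)(Oc1ccccc1)Oc1ccccc1
Why: O-Phosphorylation of a lactone enolate to a cyclic ketene acetal phosphate is well known, and adding the base to the premixed lactone and chlorophosphate at −78 °C traps enolate 18 before it can open to a ketene.

Step 10
Reactants: 19 ketene acetal phosphate
Product: 20 [6-(tert-butyldimethylsilyloxy)-7,8-dimethoxy-5-methyl-4H-chromen-2-yl]trimethylstannane
Conditions: (Me3Sn)2, Pd(PPh3)4 (cat.), LiCl, THF, reflux; chromatography on Et3N-deactivated silica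
Reagents that add atoms: hexamethylditin C[Sn](C)(C)[Sn](C)(C)C
Why: Stille-type stannylation in which zerovalent palladium inserts into the C2–O(phosphate) bond, the better of the two leaving groups on C2, and transmetalation with the distannane and reductive elimination give the alkenylstannane, as known for lactone-derived ketene acetal phosphates.

Step 11
Reactants: 12 homogeranylfarnesyl iodide; 20 2-trimethylstannyl-4H-chromene
Product: 25 4-(tert-butyldimethylsilyloxy)-6-[(2E,6E,10E,14E,18E)-3,7,11,15,19,23-hexamethyltetracosa-2,6,10,14,18,22-hexaen-1-yl]-2,3-dimethoxy-5-methylphenol, via homogeranylfarnesyllithium 21 (not isolated), via 4H-chromen-2-yllithium 22 (not isolated), via mixed lithium cuprate 23 (not isolated), via alkenylcopper lithium phenoxide 24 (not isolated)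
Conditions: 12, t-BuLi (2 equiv), Et2O/pentane, −78 °C; 20, n-BuLi (1 equiv), THF, −78 °C; CuBr·SMe2, Et2O/Me2S, −78 °C, 21 then 22; −78 → 0 °C; MeI, 0 °C → rt; aq. NH4Cl
Reagents that add atoms: methyl iodide CI
Why: Proposed new method: tin–lithium exchange gives chromen-2-yllithium 22, which together with alkyllithium 21 and CuBr·SMe2 forms the mixed cuprate 23, whose pyran C2 (the future C3') is a carbenoid carbon bearing both the metal and the aryloxy leaving group. The alkyl ligand then shifts from copper to C2 anti to the breaking C2–O1 bond (1,2-metallate rearrangement with inversion at the sp2 carbon), which forms the C3'–C4' bond, opens the pyran ring and frees the C1 phenoxide, so no ring is closed. Because O1 and C4 are held cis in the ring, inversion places copper cis and the new chain trans to the benzylic CH2, and methylation of alkenylcopper 24 by oxidative addition of MeI and reductive elimination goes with retention, so the 2'E geometry follows from the ring alone. The closest known reaction type is the rearrangement of cuprates of 5-lithio-2,3-dihydrofuran and 6-lithio-3,4-dihydro-2H-pyran used in step 4; a benzo-fused enol ether with a phenoxide leaving group has not been shown, and the better leaving group should offset the smaller ring strain. The step needs C2 metalation without loss of the acidic C4 protons, secured by tin–lithium exchange at −78 °C in place of deprotonation and by an arene without any ring C–H, and it needs a single migrating group, secured by the one-to-one alkyl/chromenyl cuprate. C-Methylation should win over O-methylation because the doubly ortho-substituted lithium phenoxide is a poor nucleophile in ether solvents without a dipolar additive.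

Step 12
Reactants: 25 O4-silylated ubiquinol-6
Product: 26 ubiquinol-6
Conditions: Bu4NF, AcOH, degassed THF, 0 °C, argon
Reagents that add atoms: none
Why: Fluoride-induced cleavage of the aryl silyl ether, buffered with acetic acid and run without oxygen, frees O4 without acid-induced cyclisation of the polyene or oxidation of the quinol to the quinone.

**Compound list**
1 | (2E,6E,10E)-geranylgeraniol | OC/C=C(\C)CC/C=C(\C)CC/C=C(\C)CCC=C(C)C | starting material
2 | (2E,6E,10E)-geranylgeranyl bromide | BrC/C=C(\C)CC/C=C(\C)CC/C=C(\C)CCC=C(C)C | intermediate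
3 | homogeranylgeranyl phenyl sulfide | c1ccccc1SCC/C=C(\C)CC/C=C(\C)CC/C=C(\C)CCC=C(C)C | intermediate
4 | homogeranylgeranyl(methyl)(phenyl)sulfonium iodide (formed in the flask) | [I-].C[S+](c1ccccc1)CC/C=C(\C)CC/C=C(\C)CC/C=C(\C)CCC=C(C)C | intermediate
5 | homogeranylgeranyl iodide | ICC/C=C(\C)CC/C=C(\C)CC/C=C(\C)CCC=C(C)C | intermediate
6 | 2,3-dihydrofuran | C1CC=CO1 | starting material
7 | homogeranylgeranyllithium (formed in the flask) | [Li]CC/C=C(\C)CC/C=C(\C)CC/C=C(\C)CCC=C(C)C | intermediate
8 | 5-lithio-2,3-dihydrofuran (formed in the flask) | [Li]C1=CCCO1 | intermediate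
9 | lithium (4,5-dihydrofuran-2-yl)(homogeranylgeranyl)cuprate (formed in the flask) | [Li+].C1CC=C(O1)[Cu-]CC/C=C(\C)CC/C=C(\C)CC/C=C(\C)CCC=C(C)C | intermediate
10 | alkenylcopper lithium alkoxide, Cu cis to the CH2CH2OLi arm (formed in the flask) | [Li]OCC/C=C(\[Cu])CC/C=C(\C)CC/C=C(\C)CC/C=C(\C)CCC=C(C)C | intermediate
11 | homogeranylfarnesol, (3E,7E,11E,15E) | OCC/C=C(\C)CC/C=C(\C)CC/C=C(\C)CC/C=C(\C)CCC=C(C)C | intermediate
12 | homogeranylfarnesyl iodide, (3E,7E,11E,15E) | ICC/C=C(\C)CC/C=C(\C)CC/C=C(\C)CC/C=C(\C)CCC=C(C)C | intermediate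
13 | 2,3-dimethoxy-5-methyl-1,4-benzoquinone | COC1=C(OC)C(=O)C(C)=CC1=O | starting material
14 | 2,3-dimethoxy-5-methylbenzene-1,4-diol | COc1c(O)c(C)cc(O)c1OC | intermediate
15 | acrylic acid | C=CC(=O)O | starting material
16 | 6-hydroxy-7,8-dimethoxy-5-methylchroman-2-one | COc1c(O)c(C)c2CCC(=O)Oc2c1OC | intermediate
17 | 6-(tert-butyldimethylsilyloxy)-7,8-dimethoxy-5-methylchroman-2-one | COc1c(O[Si](C)(C)C(C)(C)C)c(C)c2CCC(=O)Oc2c1OC | intermediate
18 | potassium enolate of 17 (formed in the flask) | [K+].COc1c(O[Si](C)(C)C(C)(C)C)c(C)c2CC=C([O-])Oc2c1OC | intermediate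
19 | 6-(tert-butyldimethylsilyloxy)-7,8-dimethoxy-5-methyl-4H-chromen-2-yl diphenyl phosphate | COc1c(O[Si](C)(C)C(C)(C)C)c(C)c2CC=C(OP(=O)(Oc3ccccc3)Oc3ccccc3)Oc2c1OC | intermediate
20 | [6-(tert-butyldimethylsilyloxy)-7,8-dimethoxy-5-methyl-4H-chromen-2-yl]trimethylstannane | COc1c(O[Si](C)(C)C(C)(C)C)c(C)c2CC=C([Sn](C)(C)C)Oc2c1OC | intermediate
21 | homogeranylfarnesyllithium (formed in the flask) | [Li]CC/C=C(\C)CC/C=C(\C)CC/C=C(\C)CC/C=C(\C)CCC=C(C)C | intermediate
22 | 6-(tert-butyldimethylsilyloxy)-7,8-dimethoxy-5-methyl-4H-chromen-2-yllithium (formed in the flask) | COc1c(O[Si](C)(C)C(C)(C)C)c(C)c2CC=C([Li])Oc2c1OC | intermediate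
23 | lithium (4H-chromen-2-yl)(homogeranylfarnesyl)cuprate (formed in the flask) | [Li+].COc1c(O[Si](C)(C)C(C)(C)C)c(C)c2CC=C([Cu-]CC/C=C(\C)CC/C=C(\C)CC/C=C(\C)CC/C=C(\C)CCC=C(C)C)Oc2c1OC | intermediate
24 | ring-opened alkenylcopper lithium phenoxide, Cu cis to the benzylic CH2 (formed in the flask) | COc1c(O[Si](C)(C)C(C)(C)C)c(C)c(C/C=C(\[Cu])CC/C=C(\C)CC/C=C(\C)CC/C=C(\C)CC/C=C(\C)CCC=C(C)C)c(O[Li])c1OC | intermediate
25 | O4-(tert-butyldimethylsilyl)ubiquinol-6, all-E | COc1c(O[Si](C)(C)C(C)(C)C)c(C)c(C/C=C(\C)CC/C=C(\C)CC/C=C(\C)CC/C=C(\C)CC/C=C(\C)CCC=C(C)C)c(O)c1OC | intermediate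
26 | ubiquinol-6, all-E | COc1c(O)c(C)c(C/C=C(\C)CC/C=C(\C)CC/C=C(\C)CC/C=C(\C)CC/C=C(\C)CCC=C(C)C)c(O)c1OC | target

**Step count**
Total step count: 12.
Longest linear sequence: 7. This holds for both branches: steps 1–5, 11, 12 from geranylgeraniol, and steps 6–10, 11, 12 from the quinone.

**Steps most likely to fail**

1. **Step 11.**
 - What may go wrong: proton transfer from the doubly activated C4 methylene to the C2 carbanion, or α-elimination of lithium phenoxide from the carbenoid before copper is reached. The alkylcopper species could also decay thermally before migration, or methylation could go to oxygen in place of carbon.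
 - The fallback uses known chemistry, forms the same C3'–C4' bond and reverses the order of the two C–C bonds. It sets out from 12 and 19.
 - Zinc insertion into 12 (Zn dust, LiCl, THF) gives homogeranylfarnesylzinc iodide F1. Negishi coupling of it with ketene acetal phosphate 19 (PdCl2(dppf), THF) gives the 2-homogeranylfarnesyl-4H-chromene F2.
 - Nickel-catalysed Kumada-type ring opening of this cyclic enol ether with MeMgBr (NiCl2(PPh3)2, toluene, reflux) replaces the C2–O bond by C2–CH3 with retention. The methyl group takes the place of the ring oxygen cis to the benzylic CH2, and the route is rejoined at 25.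

2. **Step 9.**
 - What may go wrong: opening of the aryl-ester enolate to a ketene and a phenoxide faster than O-phosphorylation, or hydrolysis of the sensitive ketene acetal phosphate on handling.
 - The fallback avoids the lactone enolate altogether. It sets out from 17.
 - Reduction with i-Bu2AlH (CH2Cl2, −78 °C) gives the chroman-2-ol F3. Benzenesulfinic acid with CaCl2 in CH2Cl2 gives the 2-(phenylsulfonyl)chroman F4.
 - Deprotonation next to the sulfone with LiN(i-Pr)2 and quenching with Bu3SnCl give the 2-sulfonyl-2-stannylchroman F5. Heating with i-Pr2NEt in toluene expels the sulfinic acid to give the 2-tributylstannyl-4H-chromene F6, a sequence known from stannyl glycals.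
 - Tin–lithium exchange with n-BuLi rejoins the route at 22.

3. **Step 7.**
 - What may go wrong: polymerisation of acrylic acid, acid-induced loss of a methyl ether, or oxidation of the hydroquinone in hot acid before C-alkylation.
 - The fallback makes the C6–C1' bond by radical chemistry on the quinone. It sets out from 13.
 - Silver-catalysed decarboxylative alkylation (Minisci-type) with monomethyl succinate (AgNO3 cat., (NH4)2S2O8, MeCN/H2O, 70 °C) gives the quinone propanoate F7.
 - Na2S2O4 reduces it to the hydroquinone propanoate F8. A trace of TsOH in warm toluene closes the lactone with loss of the ester alcohol, which rejoins the route at 16.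

**Further compounds**
F1 | step 11 | homogeranylfarnesylzinc iodide | I[Zn]CC/C=C(\C)CC/C=C(\C)CC/C=C(\C)CC/C=C(\C)CCC=C(C)C
F2 | step 11 | 6-(tert-butyldimethylsilyloxy)-2-homogeranylfarnesyl-7,8-dimethoxy-5-methyl-4H-chromene | COc1c(O[Si](C)(C)C(C)(C)C)c(C)c2CC=C(CC/C=C(\C)CC/C=C(\C)CC/C=C(\C)CC/C=C(\C)CCC=C(C)C)Oc2c1OC
F3 | step 9 | 6-(tert-butyldimethylsilyloxy)-7,8-dimethoxy-5-methylchroman-2-ol (racemic) | COc1c(O[Si](C)(C)C(C)(C)C)c(C)c2CCC(O)Oc2c1OC
F4 | step 9 | 6-(tert-butyldimethylsilyloxy)-7,8-dimethoxy-5-methyl-2-(phenylsulfonyl)chroman (racemic) | COc1c(O[Si](C)(C)C(C)(C)C)c(C)c2CCC(S(=O)(=O)c3ccccc3)Oc2c1OC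
F5 | step 9 | 6-(tert-butyldimethylsilyloxy)-7,8-dimethoxy-5-methyl-2-(phenylsulfonyl)-2-(tributylstannyl)chroman (racemic) | COc1c(O[Si](C)(C)C(C)(C)C)c(C)c2CCC([Sn](CCCC)(CCCC)CCCC)(S(=O)(=O)c3ccccc3)Oc2c1OC
F6 | step 9 | [6-(tert-butyldimethylsilyloxy)-7,8-dimethoxy-5-methyl-4H-chromen-2-yl]tributylstannane | COc1c(O[Si](C)(C)C(C)(C)C)c(C)c2CC=C([Sn](CCCC)(CCCC)CCCC)Oc2c1OC
F7 | step 7 | methyl 3-(4,5-dimethoxy-2-methyl-3,6-dioxocyclohexa-1,4-dien-1-yl)propanoate | COC(=O)CCC1=C(C)C(=O)C(OC)=C(OC)C1=O
F8 | step 7 | methyl 3-(2,5-dihydroxy-3,4-dimethoxy-6-methylphenyl)propanoate | COC(=O)CCc1c(C)c(O)c(OC)c(OC)c1O
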